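The pyranone is cut from ring A at O1–C8a and C4–C4a, two bonds on neighbouring ring A carbons. A fluoride-generated C4a≡C8a aryne inserts into the carboxyl C–O bond of an α-methoxycinnamic acid that already carries C2, C3 with its methoxy group and all of ring B; one operation gives the 2'-hydroxy-α-methoxychalcone. The C5 oxygen, tied back in a diphenylmethylene ketal with O6, flanks C4a and sends the carboxylate to C8a, while C8 stays C–H until later. The aryne precursor is an ortho-silyl aryl triflate with the triflate on C4a and the silyl group on C8a, so that its phenol has a single ortho site for metalation.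

Key step: step 10

Remark: compound 1 is taken as a purchasable aldehyde; of the two ortho-silyl triflates that give the C4a≡C8a aryne, the one with oxygen on C4a is used because its phenol has only one free ortho position, whereas a phenol with oxygen on C8a has two oxygen-flanked ortho sites (C4a and C8) and silylation at C8 would lead to the wrong aryne.

Step 1
Reactants: 1 2,3-dihydroxy-4-methoxybenzaldehyde; 2 dichlorodiphenylmethane
Product: 3 7-methoxy-2,2-diphenyl-1,3-benzodioxole-4-carbaldehyde
Conditions: Ph2CCl2 (1.3 equiv), Ph2O, 175 °C, N2 sweep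
Reagents that add atoms: none
Why: Thermal double O-alkylation of the catechol by the gem-dichloride (diphenylmethylene ketal formation) should be driven by loss of HCl and leave the aldehyde untouched.

Step 2
Reactants: 3 7-methoxy-2,2-diphenyl-1,3-benzodioxole-4-carbaldehyde
Product: 5 7-methoxy-2,2-diphenyl-1,3-benzodioxol-4-ol, via aryl formate 4 (not isolated)
Conditions: mCPBA (1.3 equiv), CH2Cl2, 0 °C to rt; aq Na2S2O3/NaHCO3 wash; then K2CO3 (cat.), MeOH, rt
Reagents that add atoms: mCPBA, O=C(OO)c1cccc(Cl)c1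
Why: Dakin oxidation of the Baeyer–Villiger type, in which the aryl group (ortho and para oxygen donors) should migrate in the peracid adduct to give the formate, which mild methanolysis cleaves to the phenol.

Step 3
Reactants: 5 7-methoxy-2,2-diphenyl-1,3-benzodioxol-4-ol
Product: 6 7-methoxy-2,2-diphenyl-1,3-benzodioxol-4-yl N-isopropylcarbamate
Conditions: iPrNCO (1.5 equiv), Et3N (0.2 equiv), CH2Cl2, rt
Reagents that add atoms: isopropyl isocyanate, CC(C)N=C=O
Why: Amine-catalysed addition of the phenol to the isocyanate (carbamoylation) should install a strong ortho-directing group that mild base can later remove.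

Step 4
Reactants: 6 7-methoxy-2,2-diphenyl-1,3-benzodioxol-4-yl N-isopropylcarbamate
Product: 10 7-methoxy-2,2-diphenyl-5-(trimethylsilyl)-1,3-benzodioxol-4-yl N-isopropylcarbamate, via N-silyl carbamate 7 (not isolated), via aryllithium 8 (not isolated), via bis-silyl carbamate 9 (not isolated)
Conditions: TBSOTf (1.1 equiv), TMEDA (1.1 equiv), Et2O, 0 °C to rt; n-BuLi (2.2 equiv), TMEDA (2 equiv), −78 °C; TMSCl (3.5 equiv), −78 °C to rt; aq NaHSO4
Reagents that add atoms: chlorotrimethylsilane, C[Si](C)(C)Cl; tert-butyldimethylsilyl triflate, CC(C)(C)[Si](C)(C)OS(=O)(=O)C(F)(F)F (N-silyl group of 7 to 9 only, lost on work-up); n-butyllithium, [Li]CCCC (lithium of 8 only)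
Why: Directed ortho-metalation, in which in situ N-silylation masks the N–H and the carbamate should direct lithiation to benzodioxole C5 (flavone C8a), the only position ortho to it, before silylation; the methoxy group is a far weaker director, so no isomer is expected.

Step 5
Reactants: 10 7-methoxy-2,2-diphenyl-5-(trimethylsilyl)-1,3-benzodioxol-4-yl N-isopropylcarbamate
Product: 12 7-methoxy-2,2-diphenyl-5-(trimethylsilyl)-1,3-benzodioxol-4-yl trifluoromethanesulfonate, via silylphenol 11 (not isolated)
Conditions: DBU (1.5 equiv), Et2NH (1.2 equiv), MeCN, 40 °C; then PhNTf2 (1.5 equiv), rt to 40 °C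
Reagents that add atoms: N-phenylbis(trifluoromethanesulfonimide), O=S(=O)(N(c1ccccc1)S(=O)(=O)C(F)(F)F)C(F)(F)F
Why: E1cB cleavage of the secondary carbamate (isopropyl isocyanate is trapped by diethylamine) should free the phenoxide without touching the aryl–silicon bond, and sulfonylation in the same pot gives the ortho-silyl aryl triflate.

Step 6
Reactants: 13 methyl 3,5-dihydroxy-4-methoxybenzoate
Product: 14 methyl 3,5-bis(benzyloxy)-4-methoxybenzoate
Conditions: BnBr (2.4 equiv), K2CO3 (3 equiv), DMF, 60 °C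
Reagents that add atoms: benzyl bromide, BrCc1ccccc1
Why: Williamson etherification of both phenols should be straightforward, and benzyl is chosen because it leaves by hydrogenolysis together with the ketal in the last step.

Step 7
Reactants: 14 methyl 3,5-bis(benzyloxy)-4-methoxybenzoate
Product: 15 [3,5-bis(benzyloxy)-4-methoxyphenyl]methanol
Conditions: LiAlH4 (1.2 equiv), THF, 0 °C to rt; aq NaOH work-up
Reagents that add atoms: none
Why: Hydride reduction of the aryl ester should stop at the benzylic alcohol and leave the benzyl and methyl ethers untouched.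

Step 8
Reactants: 15 [3,5-bis(benzyloxy)-4-methoxyphenyl]methanol
Product: 16 3,5-bis(benzyloxy)-4-methoxybenzaldehyde
Conditions: MnO2 (activated, 10 equiv), CH2Cl2, rt
Reagents that add atoms: none
Why: Activated MnO2 should oxidise the electron-rich benzylic alcohol selectively to the aldehyde without over-oxidation.

Step 9
Reactants: 16 3,5-bis(benzyloxy)-4-methoxybenzaldehyde; 17 methyl methoxyacetate
Product: 19 (Z)-3-[3,5-bis(benzyloxy)-4-methoxyphenyl]-2-methoxyacrylic acid, via methyl ester 18 (not isolated)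
Conditions: NaOMe (3 equiv), methyl methoxyacetate (4 equiv), THF, 0 °C to 50 °C; then 2 M aq NaOH, 60 °C; then 2 M HCl to pH 2
Reagents that add atoms: sodium hydroxide, [Na+].[OH-]
Why: Claisen-type aldol condensation of the ester enolate with the non-enolisable aldehyde and elimination should give the α-methoxycinnamate in its thermodynamically preferred Z form (aryl trans to carboxyl), which hydroxide then saponifies.

Step 10
Reactants: 12 7-methoxy-2,2-diphenyl-5-(trimethylsilyl)-1,3-benzodioxol-4-yl trifluoromethanesulfonate; 19 (Z)-3-[3,5-bis(benzyloxy)-4-methoxyphenyl]-2-methoxyacrylic acid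
Product: 21 (Z)-3-[3,5-bis(benzyloxy)-4-methoxyphenyl]-1-(5-hydroxy-7-methoxy-2,2-diphenyl-1,3-benzodioxol-4-yl)-2-methoxyprop-2-en-1-one, via aryne 20 (not isolated)
Conditions: 12 (1.5 equiv), 19 (1.0 equiv), CsF (4 equiv, anhydrous), THF, 125 °C, sealed tube
Reagents that add atoms: none
Why: Fluoride attacks silicon on C8a and triflate leaves from C4a to give aryne 20; the cesium carboxylate of 19 adds through oxygen to C8a, the C4a carbanion attacks the neighbouring ester carbonyl in a 4-exo-trig closure, and the strained four-membered alkoxide opens by C–O cleavage to the ortho-acyl phenoxide, so one carboxyl oxygen becomes the C8a hydroxyl (later O1) and the acyl carbon (C4) is bonded to C4a. The closest known reaction type is the fluoride-induced insertion of arynes into the C–O bond of carboxylic acids, cinnamic acids included, which gives ortho-hydroxyaryl ketones. No ring persists, since the four-membered ring is only a transient intermediate. No stereocentre is formed and the Z alkene of 19 should be carried through unchanged. The step needs regioselective oxygen attack at C8a, which the C5 ketal oxygen should secure by its inductive pull and by the angle distortion that the fused five-membered ring imposes on the aryne, while C8 bears only hydrogen so that no second oxygen competes and the carbanion sits on C4a next to that oxygen. It also needs acyl capture to outrun protonation of the carbanion, which aprotic THF, anhydrous CsF and the high temperature should favour.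

Step 11
Reactants: 21 (Z)-3-[3,5-bis(benzyloxy)-4-methoxyphenyl]-1-(5-hydroxy-7-methoxy-2,2-diphenyl-1,3-benzodioxol-4-yl)-2-methoxyprop-2-en-1-one
Product: 22 (Z)-3-[3,5-bis(benzyloxy)-4-methoxyphenyl]-1-(5-hydroxy-6-iodo-7-methoxy-2,2-diphenyl-1,3-benzodioxol-4-yl)-2-methoxyprop-2-en-1-one
Conditions: NIS (1.05 equiv), MeCN–CH2Cl2, 0 °C to rt, dark
Reagents that add atoms: N-iodosuccinimide, O=C1CCC(=O)N1I
Why: Electrophilic aromatic iodination ortho to the free phenol should occur at C8, the only unsubstituted ring A carbon, which is activated by oxygen on C8a and C7 (ortho) and on C5 (para) and should outcompete ring B and the push-pull enol ether.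

Step 12
Reactants: 22 (Z)-3-[3,5-bis(benzyloxy)-4-methoxyphenyl]-1-(5-hydroxy-6-iodo-7-methoxy-2,2-diphenyl-1,3-benzodioxol-4-yl)-2-methoxyprop-2-en-1-one
Product: 24 2-[3,5-bis(benzyloxy)-4-methoxyphenyl]-8-iodo-3,7-dimethoxy-5,6-[(diphenylmethylene)dioxy]-4H-chromen-4-one, via flavanone 23 (not isolated)
Conditions: I2 (0.2 equiv), DMSO, 120 °C
Reagents that add atoms: none
Why: Iodine–DMSO oxidative cyclisation, in which 6-endo oxa-Michael addition of the C8a phenol to the enone β-carbon should give the 3-methoxychroman-4-one, which is iodinated at C3 and loses HI to the flavone while DMSO reoxidises the iodide.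

Step 13
Reactants: 24 2-[3,5-bis(benzyloxy)-4-methoxyphenyl]-8-iodo-3,7-dimethoxy-5,6-[(diphenylmethylene)dioxy]-4H-chromen-4-one
Product: 25 2-[3,5-bis(benzyloxy)-4-methoxyphenyl]-3,7,8-trimethoxy-5,6-[(diphenylmethylene)dioxy]-4H-chromen-4-one
Conditions: CuI (10 mol %), 3,4,7,8-tetramethyl-1,10-phenanthroline (20 mol %), Cs2CO3 (2 equiv), MeOH–toluene, 110 °C, sealed tube
Reagents that add atoms: methanol, CO
Why: Ullmann-type copper-catalysed C–O coupling of the aryl iodide with methanol should install the C8 methoxy group under carbonate base, which the flavone, the benzyl ethers and the ketal tolerate.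

Step 14
Reactants: 25 2-[3,5-bis(benzyloxy)-4-methoxyphenyl]-3,7,8-trimethoxy-5,6-[(diphenylmethylene)dioxy]-4H-chromen-4-one
Product: 26 5,6,3',5'-tetrahydroxy-3,7,8,4'-tetramethoxyflavone
Conditions: H2 (1 atm), Pd(OH)2/C, THF–MeOH (degassed), rt
Reagents that add atoms: none
Why: Catalytic hydrogenolysis should cleave both benzyl ethers and the two benzylic C–O bonds of the diphenylmethylene ketal in one operation, while the methyl ethers and the tetrasubstituted C2=C3 bond of the flavone are left alone.

Compound list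
1 | 2,3-dihydroxy-4-methoxybenzaldehyde | COc1ccc(C=O)c(O)c1O | starting material
2 | dichlorodiphenylmethane | ClC(Cl)(c1ccccc1)c1ccccc1 | starting material
3 | 7-methoxy-2,2-diphenyl-1,3-benzodioxole-4-carbaldehyde | COc1ccc(C=O)c2OC(c3ccccc3)(c3ccccc3)Oc12 | intermediate
4 | 7-methoxy-2,2-diphenyl-1,3-benzodioxol-4-yl formate | COc1ccc(OC=O)c2OC(c3ccccc3)(c3ccccc3)Oc12 | intermediate (not isolated)
5 | 7-methoxy-2,2-diphenyl-1,3-benzodioxol-4-ol | COc1ccc(O)c2OC(c3ccccc3)(c3ccccc3)Oc12 | intermediate
6 | 7-methoxy-2,2-diphenyl-1,3-benzodioxol-4-yl N-isopropylcarbamate | COc1ccc(OC(=O)NC(C)C)c2OC(c3ccccc3)(c3ccccc3)Oc12 | intermediate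
7 | 7-methoxy-2,2-diphenyl-1,3-benzodioxol-4-yl N-(tert-butyldimethylsilyl)-N-isopropylcarbamate | COc1ccc(OC(=O)N(C(C)C)[Si](C)(C)C(C)(C)C)c2OC(c3ccccc3)(c3ccccc3)Oc12 | intermediate (not isolated)
8 | 5-lithio-7-methoxy-2,2-diphenyl-1,3-benzodioxol-4-yl N-(tert-butyldimethylsilyl)-N-isopropylcarbamate | COc1cc([Li])c(OC(=O)N(C(C)C)[Si](C)(C)C(C)(C)C)c2OC(c3ccccc3)(c3ccccc3)Oc12 | intermediate (not isolated)
9 | 7-methoxy-2,2-diphenyl-5-(trimethylsilyl)-1,3-benzodioxol-4-yl N-(tert-butyldimethylsilyl)-N-isopropylcarbamate | COc1cc([Si](C)(C)C)c(OC(=O)N(C(C)C)[Si](C)(C)C(C)(C)C)c2OC(c3ccccc3)(c3ccccc3)Oc12 | intermediate (not isolated)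
10 | 7-methoxy-2,2-diphenyl-5-(trimethylsilyl)-1,3-benzodioxol-4-yl N-isopropylcarbamate | COc1cc([Si](C)(C)C)c(OC(=O)NC(C)C)c2OC(c3ccccc3)(c3ccccc3)Oc12 | intermediate
11 | 7-methoxy-2,2-diphenyl-5-(trimethylsilyl)-1,3-benzodioxol-4-ol | COc1cc([Si](C)(C)C)c(O)c2OC(c3ccccc3)(c3ccccc3)Oc12 | intermediate (not isolated)
12 | 7-methoxy-2,2-diphenyl-5-(trimethylsilyl)-1,3-benzodioxol-4-yl trifluoromethanesulfonate (triflate on flavone C4a, silyl on flavone C8a) | COc1cc([Si](C)(C)C)c(OS(=O)(=O)C(F)(F)F)c2OC(c3ccccc3)(c3ccccc3)Oc12 | intermediate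
13 | methyl 3,5-dihydroxy-4-methoxybenzoate | COC(=O)c1cc(O)c(OC)c(O)c1 | starting material
14 | methyl 3,5-bis(benzyloxy)-4-methoxybenzoate | COC(=O)c1cc(OCc2ccccc2)c(OC)c(OCc2ccccc2)c1 | intermediate
15 | [3,5-bis(benzyloxy)-4-methoxyphenyl]methanol | COc1c(OCc2ccccc2)cc(CO)cc1OCc1ccccc1 | intermediate
16 | 3,5-bis(benzyloxy)-4-methoxybenzaldehyde | COc1c(OCc2ccccc2)cc(C=O)cc1OCc1ccccc1 | intermediate
17 | methyl methoxyacetate | COCC(=O)OC | starting material
18 | methyl (Z)-3-[3,5-bis(benzyloxy)-4-methoxyphenyl]-2-methoxyacrylate | CO/C(=C\c1cc(OCc2ccccc2)c(OC)c(OCc2ccccc2)c1)C(=O)OC | intermediate (not isolated)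
19 | (Z)-3-[3,5-bis(benzyloxy)-4-methoxyphenyl]-2-methoxyacrylic acid | CO/C(=C\c1cc(OCc2ccccc2)c(OC)c(OCc2ccccc2)c1)C(=O)O | intermediate
20 | 4,5-didehydro-7-methoxy-2,2-diphenyl-1,3-benzodioxole (aryne between flavone C4a and C8a) | COC1=CC#CC2=C1OC(c1ccccc1)(c1ccccc1)O2 | intermediate (not isolated)
21 | (Z)-3-[3,5-bis(benzyloxy)-4-methoxyphenyl]-1-(5-hydroxy-7-methoxy-2,2-diphenyl-1,3-benzodioxol-4-yl)-2-methoxyprop-2-en-1-one | CO/C(=C\c1cc(OCc2ccccc2)c(OC)c(OCc2ccccc2)c1)C(=O)c1c(O)cc(OC)c2OC(c3ccccc3)(c3ccccc3)Oc12 | intermediate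
22 | (Z)-3-[3,5-bis(benzyloxy)-4-methoxyphenyl]-1-(5-hydroxy-6-iodo-7-methoxy-2,2-diphenyl-1,3-benzodioxol-4-yl)-2-methoxyprop-2-en-1-one | CO/C(=C\c1cc(OCc2ccccc2)c(OC)c(OCc2ccccc2)c1)C(=O)c1c(O)c(I)c(OC)c2OC(c3ccccc3)(c3ccccc3)Oc12 | intermediate
23 | 2-[3,5-bis(benzyloxy)-4-methoxyphenyl]-8-iodo-3,7-dimethoxy-5,6-[(diphenylmethylene)dioxy]chroman-4-one (racemic, C2/C3 diastereomers not defined) | COc1c(OCc2ccccc2)cc(C2Oc3c(I)c(OC)c4OC(c5ccccc5)(c5ccccc5)Oc4c3C(=O)C2OC)cc1OCc1ccccc1 | intermediate (not isolated)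
24 | 2-[3,5-bis(benzyloxy)-4-methoxyphenyl]-8-iodo-3,7-dimethoxy-5,6-[(diphenylmethylene)dioxy]-4H-chromen-4-one | COc1c(OCc2ccccc2)cc(-c2oc3c(I)c(OC)c4OC(c5ccccc5)(c5ccccc5)Oc4c3c(=O)c2OC)cc1OCc1ccccc1 | intermediate
25 | 2-[3,5-bis(benzyloxy)-4-methoxyphenyl]-3,7,8-trimethoxy-5,6-[(diphenylmethylene)dioxy]-4H-chromen-4-one | COc1c(OCc2ccccc2)cc(-c2oc3c(OC)c(OC)c4OC(c5ccccc5)(c5ccccc5)Oc4c3c(=O)c2OC)cc1OCc1ccccc1 | intermediate
26 | 5,6,3',5'-tetrahydroxy-3,7,8,4'-tetramethoxyflavone | COc1c(O)cc(-c2oc3c(OC)c(OC)c(O)c(O)c3c(=O)c2OC)cc1O | target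

Total step count: 14.
Longest linear sequence: 10 steps (steps 1 to 5, then 10 to 14, from compound 1).

Steps most likely to fail

Step 10. The C4a carbanion may be protonated before it reaches the cross-conjugated, donor-substituted carbonyl, which would end in simple O-arylation. The enoate may also be consumed by conjugate addition or by onward ring closure under hot fluoride, and excess aryne may arylate the product phenol. The fallback sets out from 12 and 16. Aryne 20 would be generated in the same way (CsF, THF, 125 °C) in the presence of methoxyacetic acid, whose saturated and more electrophilic carbonyl should be captured faster and which has no enoate, to give 1-(5-hydroxy-7-methoxy-2,2-diphenyl-1,3-benzodioxol-4-yl)-2-methoxyethan-1-one F1. Claisen–Schmidt condensation of F1 with aldehyde 16 (KOH, EtOH, rt) would then build the Cα=Cβ bond after the insertion and come back to the route at chalcone 21.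

Step 12. The hot iodine/HI medium may take the C8 iodine off the very electron-rich ring again (protodeiodination) or erode the ketal while the cyclisation is still under way. The fallback sets out from 21 and reverses the order of events. Cyclisation of 21 (I2 0.2 equiv, DMSO, 120 °C) would pass through 2-[3,5-bis(benzyloxy)-4-methoxyphenyl]-3,7-dimethoxy-5,6-[(diphenylmethylene)dioxy]chroman-4-one F2, which is not isolated, to 2-[3,5-bis(benzyloxy)-4-methoxyphenyl]-3,7-dimethoxy-5,6-[(diphenylmethylene)dioxy]-4H-chromen-4-one F3. Iodination of F3 (NIS, TFA cat., MeCN, rt) should then go to C8, the only free ring A position, which lies between O1 and the C7 methoxy group and para to the C5 oxygen. Ring B is activated by only two oxygens per open position and is attached to the electron-poor pyranone. The fallback comes back to the route at 24.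

Step 13. The iodide on C8 has two ortho substituents and may undergo reductive dehalogenation instead of C–O coupling, and alkoxide may attack C2 and open the pyranone. The fallback sets out from 24. Miyaura borylation (B2pin2, Pd(dppf)Cl2, KOAc, dioxane, 90 °C) would give 2-[3,5-bis(benzyloxy)-4-methoxyphenyl]-3,7-dimethoxy-5,6-[(diphenylmethylene)dioxy]-8-(4,4,5,5-tetramethyl-1,3,2-dioxaborolan-2-yl)-4H-chromen-4-one F4. Oxidation (NaBO3·4H2O, THF–H2O, rt) would give 2-[3,5-bis(benzyloxy)-4-methoxyphenyl]-8-hydroxy-3,7-dimethoxy-5,6-[(diphenylmethylene)dioxy]-4H-chromen-4-one F5. O-Methylation (MeI, K2CO3, acetone, reflux) would come back to the route at 25.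

Further compounds
F1 | step 10 | 1-(5-hydroxy-7-methoxy-2,2-diphenyl-1,3-benzodioxol-4-yl)-2-methoxyethan-1-one | COCC(=O)c1c(O)cc(OC)c2OC(c3ccccc3)(c3ccccc3)Oc12
F2 | step 12 | 2-[3,5-bis(benzyloxy)-4-methoxyphenyl]-3,7-dimethoxy-5,6-[(diphenylmethylene)dioxy]chroman-4-one (racemic, C2/C3 diastereomers not defined) | COc1c(OCc2ccccc2)cc(C2Oc3cc(OC)c4OC(c5ccccc5)(c5ccccc5)Oc4c3C(=O)C2OC)cc1OCc1ccccc1
F3 | step 12 | 2-[3,5-bis(benzyloxy)-4-methoxyphenyl]-3,7-dimethoxy-5,6-[(diphenylmethylene)dioxy]-4H-chromen-4-one | COc1c(OCc2ccccc2)cc(-c2oc3cc(OC)c4OC(c5ccccc5)(c5ccccc5)Oc4c3c(=O)c2OC)cc1OCc1ccccc1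
F4 | step 13 | 2-[3,5-bis(benzyloxy)-4-methoxyphenyl]-3,7-dimethoxy-5,6-[(diphenylmethylene)dioxy]-8-(4,4,5,5-tetramethyl-1,3,2-dioxaborolan-2-yl)-4H-chromen-4-one | COc1c(OCc2ccccc2)cc(-c2oc3c(B4OC(C)(C)C(C)(C)O4)c(OC)c4OC(c5ccccc5)(c5ccccc5)Oc4c3c(=O)c2OC)cc1OCc1ccccc1
F5 | step 13 | 2-[3,5-bis(benzyloxy)-4-methoxyphenyl]-8-hydroxy-3,7-dimethoxy-5,6-[(diphenylmethylene)dioxy]-4H-chromen-4-one | COc1c(OCc2ccccc2)cc(-c2oc3c(O)c(OC)c4OC(c5ccccc5)(c5ccccc5)Oc4c3c(=O)c2OC)cc1OCc1ccccc1
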